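The flavone is disconnected at C4–C4a of ring C, so that the pyranone closes last by intramolecular Friedel–Crafts acylation of a β-aryloxycinnamic acid whose O1–C2 bond already exists. The route exploits ring A: C4a sits para to the C7 oxygen and ortho to O1, with only C5–H beside it, so it is the most nucleophilic and least hindered carbon for attack on the activated C4 carboxyl. One operation forms C4–C4a, closes ring C and delivers the chromen-4-one oxidation level directly. The precursor is the (Z)-3-aryloxy-3-arylacrylic acid carrying ring A as a 3-benzyloxy-4-methoxyphenoxy group and ring B as 3,4,5-trimethoxyphenyl; benzyl masks O7 and falls to hydrogenolysis.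

Key step: step 5

Assumption: 1, 4 and 5 are bought; the C2=C3 geometry is taken to be mobile under acid (rotation in the oxygen-stabilised cation), so step 5 should not depend on geometric purity from step 3.

Step 1
Reactants: 1 3-(benzyloxy)-4-methoxybenzaldehyde
Product: 3 3-(benzyloxy)-4-methoxyphenol, via aryl formate 2 (not isolated)
Conditions: mCPBA, CH2Cl2, 0 °C to rt; aq. Na2S2O3/NaHCO3 wash; then K2CO3 (cat.), MeOH, rt
Reagents that add atoms: 3-chloroperoxybenzoic acid (mCPBA), OOC(=O)c1cccc(Cl)c1
Why: Baeyer–Villiger (Dakin-type) oxidation, in which the electron-rich aryl group with its para methoxy donor migrates in the peracid adduct in preference to hydride to give formate 2, which base-catalysed methanolysis cleaves without touching the benzyl or methyl ethers.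

Step 2
Reactants: 4 5-iodo-1,2,3-trimethoxybenzene; 5 ethyl propiolate
Product: 6 ethyl 3-(3,4,5-trimethoxyphenyl)prop-2-ynoate
Conditions: PdCl2(PPh3)2 (2 mol%), CuI (4 mol%), K2CO3 (2 equiv), THF, 65 °C; 5 (3 equiv) added in portions
Reagents that add atoms: none
Why: Sonogashira coupling of an aryl iodide with a terminal alkyne, run with a carbonate base in place of an amine so that no nucleophilic base adds to the propiolate.

Step 3
Reactants: 3 3-(benzyloxy)-4-methoxyphenol; 6 ethyl 3-(3,4,5-trimethoxyphenyl)prop-2-ynoate
Product: 7 ethyl (Z)-3-[3-(benzyloxy)-4-methoxyphenoxy]-3-(3,4,5-trimethoxyphenyl)prop-2-enoate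
Conditions: Cs2CO3 (0.3 equiv), dry DMF, 60 °C
Reagents that add atoms: none
Why: Base-catalysed oxa-Michael addition (hydrophenoxylation) of the phenoxide to the β-carbon of the ynoate, the future C2, in which anti protonation of the allenolate places the aryloxy group cis to the ester and should give the Z alkene with O1–C2 fixed.

Step 4
Reactants: 7 ethyl (Z)-3-[3-(benzyloxy)-4-methoxyphenoxy]-3-(3,4,5-trimethoxyphenyl)prop-2-enoate
Product: 8 (Z)-3-[3-(benzyloxy)-4-methoxyphenoxy]-3-(3,4,5-trimethoxyphenyl)prop-2-enoic acid
Conditions: LiOH·H2O (3 equiv), THF/MeOH/H2O, rt; then 1 M HCl, 0 °C, to pH 3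
Reagents that add atoms: lithium hydroxide, [Li+].[OH-]
Why: Saponification by acyl–oxygen cleavage, in which the β-aryloxy enoate behaves as a vinylogous carbonate that should resist conjugate attack by hydroxide at room temperature, and brief cold acidification frees the acid without hydrolysing the enol ether.

Step 5
Reactants: 8 (Z)-3-[3-(benzyloxy)-4-methoxyphenoxy]-3-(3,4,5-trimethoxyphenyl)prop-2-enoic acid
Product: 10 7-(benzyloxy)-6-methoxy-2-(3,4,5-trimethoxyphenyl)-4H-chromen-4-one, via mixed trifluoroacetic anhydride 9 (not isolated)
Conditions: TFAA (3 equiv), CH2Cl2, 0 °C to rt; aq. NaHCO3 work-up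
Reagents that add atoms: none
Why: TFAA turns the acid into mixed anhydride 9, which ionises with help from the liberated trifluoroacetic acid to an acyl cation stabilised by the β-aryloxy and β-aryl groups; this attacks the ring A carbon para to the benzyloxy group and ortho to O1, and proton loss gives the pyranone at the flavone oxidation level. The closest known reaction type is the anhydride- or acid-mediated intramolecular Friedel–Crafts acylation that converts β-aryloxycinnamic acids into flavones and 2-aryloxybenzoic acids into xanthones. Ring C closes in a six-membered exo mode (6-exo-trig at the acyl carbon, whose C=O stays outside the new ring). No stereocentre is formed. The step needs regioselectivity on ring A, secured by the para benzyloxy donor and by the crowding of the other ortho carbon between O1 and the benzyloxy group, and chemoselectivity against closure onto ring B, secured by the Z geometry that holds the acyl group beside the aryloxy ring and by the strain of the five-membered indenone alternative. Working at or below room temperature without a mineral or metal Lewis acid should leave the benzyl ether intact.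

Step 6
Reactants: 10 7-(benzyloxy)-6-methoxy-2-(3,4,5-trimethoxyphenyl)-4H-chromen-4-one
Product: 11 Prosogerin D, 7-hydroxy-6-methoxy-2-(3,4,5-trimethoxyphenyl)-4H-chromen-4-one
Conditions: H2 (1 atm), 10% Pd/C, EtOAc/MeOH, rt; stopped at full conversion
Reagents that add atoms: none
Why: Catalytic hydrogenolysis of the benzyl aryl ether, in which the benzylic C–O bond should cleave well before the conjugated C2=C3 bond of the chromone is reduced and the methyl ethers are inert.

Compound list
1 | 3-(benzyloxy)-4-methoxybenzaldehyde | O=Cc1ccc(OC)c(OCc2ccccc2)c1 | starting material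
2 | 3-(benzyloxy)-4-methoxyphenyl formate | O=COc1ccc(OC)c(OCc2ccccc2)c1 | intermediate (not isolated)
3 | 3-(benzyloxy)-4-methoxyphenol | Oc1ccc(OC)c(OCc2ccccc2)c1 | intermediate
4 | 5-iodo-1,2,3-trimethoxybenzene | COc1cc(I)cc(OC)c1OC | starting material
5 | ethyl propiolate | CCOC(=O)C#C | starting material
6 | ethyl 3-(3,4,5-trimethoxyphenyl)prop-2-ynoate | CCOC(=O)C#Cc1cc(OC)c(OC)c(OC)c1 | intermediate
7 | ethyl (Z)-3-[3-(benzyloxy)-4-methoxyphenoxy]-3-(3,4,5-trimethoxyphenyl)prop-2-enoate | CCOC(=O)/C=C(\Oc1ccc(OC)c(OCc2ccccc2)c1)c1cc(OC)c(OC)c(OC)c1 | intermediate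
8 | (Z)-3-[3-(benzyloxy)-4-methoxyphenoxy]-3-(3,4,5-trimethoxyphenyl)prop-2-enoic acid | OC(=O)/C=C(\Oc1ccc(OC)c(OCc2ccccc2)c1)c1cc(OC)c(OC)c(OC)c1 | intermediate
9 | (Z)-3-[3-(benzyloxy)-4-methoxyphenoxy]-3-(3,4,5-trimethoxyphenyl)prop-2-enoic trifluoroacetic anhydride | FC(F)(F)C(=O)OC(=O)/C=C(\Oc1ccc(OC)c(OCc2ccccc2)c1)c1cc(OC)c(OC)c(OC)c1 | intermediate (not isolated)
10 | 7-(benzyloxy)-6-methoxy-2-(3,4,5-trimethoxyphenyl)-4H-chromen-4-one | COc1cc2c(=O)cc(-c3cc(OC)c(OC)c(OC)c3)oc2cc1OCc1ccccc1 | intermediate
11 | Prosogerin D, 7-hydroxy-6-methoxy-2-(3,4,5-trimethoxyphenyl)-4H-chromen-4-one | COc1cc2c(=O)cc(-c3cc(OC)c(OC)c(OC)c3)oc2cc1O | target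

Total step count: 6
Longest linear sequence: 5 steps (steps 1, 3, 4, 5, 6 from 1; equally steps 2, 3, 4, 5, 6 from 4)

Steps most likely to fail

Step 5. The acyl cation is strongly stabilised by the β-oxygen, which also draws the O1 lone pair away from ring A, so the mixed anhydride may simply persist. Acid-promoted loss or migration of the benzyl group and closure onto ring B are the other ways the step could go wrong. The fallback builds the same C4–C4a bond by palladium-catalysed carbonylation; it sets out from 3 and comes back at 10. Phenol 3 is iodinated with N-iodosuccinimide (MeCN, 0 °C), which should enter para to the benzyloxy group and ortho to the hydroxyl, to give 5-(benzyloxy)-2-iodo-4-methoxyphenol F1. F1 is then heated under CO (1 atm) with PdCl2(PPh3)2 in Et2NH at about 100 °C together with 5-ethynyl-1,2,3-trimethoxybenzene F4 (purchasable, or made from 4 as in the fallback to step 2). The carbonylative Sonogashira coupling gives 1-[4-(benzyloxy)-2-hydroxy-5-methoxyphenyl]-3-(3,4,5-trimethoxyphenyl)prop-2-yn-1-one F2, which is not isolated and should close by amine-mediated 6-endo addition of the phenol to the ynone to give 10.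

Step 2. Oligomerisation of ethyl propiolate and copper-mediated alkyne homocoupling may outrun the coupling at the electron-rich aryl iodide. The fallback installs the alkyne first and the ester carbon afterwards; it sets out from 4 and comes back at 6. Sonogashira coupling of 4 with ethynyltrimethylsilane (PdCl2(PPh3)2, CuI, Et3N, THF, 50 °C) gives trimethyl[(3,4,5-trimethoxyphenyl)ethynyl]silane F3. Methanolysis (K2CO3 cat., MeOH, rt) gives 5-ethynyl-1,2,3-trimethoxybenzene F4. Deprotonation with n-BuLi (THF, −78 °C) and trapping of the lithium acetylide with ethyl chloroformate gives 6.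

Step 3. Conjugate addition to the donor-substituted ynoate may be slow, the phenoxide may instead take the acyl group from the ethyl ester, and reversible addition may erode the alkene geometry. The fallback forms the O1–C2 bond by substitution at a vinyl iodide of defined geometry; it sets out from 6 and comes back at 7. Anti hydroiodination of 6 (NaI, AcOH, 110 °C) gives ethyl (Z)-3-iodo-3-(3,4,5-trimethoxyphenyl)prop-2-enoate F5. Ullmann-type C–O coupling of F5 with phenol 3 (CuI 10 mol%, N,N-dimethylglycine 20 mol%, Cs2CO3, dioxane, 90 °C) should proceed with retention and give 7.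

Further compounds
F1 | step 5 | 5-(benzyloxy)-2-iodo-4-methoxyphenol | Oc1cc(OCc2ccccc2)c(OC)cc1I
F2 | step 5 | 1-[4-(benzyloxy)-2-hydroxy-5-methoxyphenyl]-3-(3,4,5-trimethoxyphenyl)prop-2-yn-1-one | O=C(C#Cc1cc(OC)c(OC)c(OC)c1)c1cc(OC)c(OCc2ccccc2)cc1O
F3 | step 2 | trimethyl[(3,4,5-trimethoxyphenyl)ethynyl]silane | COc1cc(C#C[Si](C)(C)C)cc(OC)c1OC
F4 | step 2 | 5-ethynyl-1,2,3-trimethoxybenzene | COc1cc(C#C)cc(OC)c1OC
F5 | step 3 | ethyl (Z)-3-iodo-3-(3,4,5-trimethoxyphenyl)prop-2-enoate | CCOC(=O)/C=C(\I)c1cc(OC)c(OC)c(OC)c1
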